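C1–C6 are the arene carbons: C1 carries the benzylic CH2O carbon C7, C3 the angelate oxygen, C4 the side chain. C8 is the quaternary oxirane carbon, C9 the oxirane CH2 and C10 the acetoxymethyl carbon. Feature: C9 and C10 both sit on C8, so in the 2-arylallyl acetate the acetate C=O oxygen can reach C8 through a five-membered 1,3-dioxolan-2-ylium ring (C8, C10, two O, acetyl C) while C9 takes bromine. That oxygen ends as the oxirane oxygen.
Oxirane C8–O–C9 ⇒ C8-hydroxy/C9-bromide (base closure) ⇒ 2-arylallyl acetate + NBS + water under a chiral cinchona dimer, which sets C8.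
C4–C8 ⇒ Negishi coupling of an arylzinc iodide with silyl-protected 2-bromoallyl alcohol. Silyl is exchanged for acetyl only after the palladium step, because 2-bromoallyl acetate would ionise at C10–O with zerovalent palladium.
Esters: the C7 ester comes from a Mitsunobu reaction with bought (R)-2-methylbutanoic acid and the aryl angelate from a mixed anhydride, both on 5-(hydroxymethyl)-2-iodophenol made from methyl 3-hydroxy-4-iodobenzoate.
Ring order: the arene is bought, the dioxolanylium ring is formed and opened inside the key step, and the oxirane is closed last.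

Key step: step 8

Assumption: the alkene face is chosen by the cinchona dimer, as in halocyclisations of 1,1-disubstituted aryl alkenes. Of the pseudo-enantiomeric dimers (DHQD)2PHAL and (DHQ)2PHAL, whichever gives the required C8 configuration is used.

Step 1
Reactants: 1 methyl 3-hydroxy-4-iodobenzoate
Product: 2 5-(hydroxymethyl)-2-iodophenol
Conditions: i-Bu2AlH (3.5 equiv), CH2Cl2, −78 → 0 °C; aq. potassium sodium tartrate
Reagents that add atoms: none
Why: Hydride reduction of the ester with i-Bu2AlH (one equivalent is spent on the phenol) should give the benzylic alcohol and leave the aryl–iodine bond alone at low temperature.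

Step 2
Reactants: 2 5-(hydroxymethyl)-2-iodophenol; 3 (R)-2-methylbutanoic acid
Product: 4 (3-hydroxy-4-iodophenyl)methyl (2R)-2-methylbutanoate
Conditions: PPh3, DIAD, THF, 0 °C → rt
Reagents that add atoms: none
Why: In this Mitsunobu esterification only the aliphatic C7 hydroxyl is activated and the carboxylate, far more acidic than the iodophenol, is the nucleophile, so the phenol stays free and the acid, never activated at its carbonyl, keeps its (R) centre.

Step 3
Reactants: 4 (3-hydroxy-4-iodophenyl)methyl (2R)-2-methylbutanoate; 5 angelic acid; 6 2,4,6-trichlorobenzoyl chloride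
Product: 8 2-iodo-5-[[(2R)-2-methylbutanoyl]oxymethyl]phenyl (Z)-2-methylbut-2-enoate, via angelic 2,4,6-trichlorobenzoic anhydride 7 (not isolated)
Conditions: 5, 6, Et3N, toluene, rt; then 4, Et3N, toluene, rt → 40 °C (no DMAP)
Reagents that add atoms: none
Why: In this Yamaguchi-type mixed-anhydride esterification the phenol attacks the unhindered angeloyl carbonyl of 7, and omitting nucleophilic catalysts avoids the addition–elimination that turns angelates into tiglates.

Step 4
Reactants: 9 2-bromoallyl alcohol
Product: 10 [(2-bromoprop-2-en-1-yl)oxy](tert-butyl)dimethylsilane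
Conditions: TBSCl, imidazole, CH2Cl2, 0 °C → rt
Reagents that add atoms: tert-butyldimethylsilyl chloride, CC(C)(C)[Si](C)(C)Cl
Why: Imidazole-promoted silylation of the primary alcohol turns the allylic oxygen into a group that cannot leave in the palladium step.

Step 5
Reactants: 8 2-iodo-5-[[(2R)-2-methylbutanoyl]oxymethyl]phenyl (Z)-2-methylbut-2-enoate; 10 [(2-bromoprop-2-en-1-yl)oxy](tert-butyl)dimethylsilane; 11 zinc
Product: 13 2-[3-(tert-butyldimethylsilyloxy)prop-1-en-2-yl]-5-[[(2R)-2-methylbutanoyl]oxymethyl]phenyl (Z)-2-methylbut-2-enoate, via arylzinc iodide 12 (not isolated)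
Conditions: Zn dust (BrCH2CH2Br/TMSCl-activated), LiCl, THF, 25–40 °C; then 10, Pd(OAc)2 (2 mol %), SPhos (4 mol %), THF, 25 °C
Reagents that add atoms: none
Why: LiCl-mediated direct zinc insertion tolerates esters and is helped by the ortho-acyloxy group, and the Negishi coupling then joins C4 to C8 at the vinylic C–Br bond because the silyl ether, unlike an acetate, cannot form a π-allyl complex with zerovalent palladium.

Step 6
Reactants: 13 2-[3-(tert-butyldimethylsilyloxy)prop-1-en-2-yl]-5-[[(2R)-2-methylbutanoyl]oxymethyl]phenyl (Z)-2-methylbut-2-enoate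
Product: 14 2-(3-hydroxyprop-1-en-2-yl)-5-[[(2R)-2-methylbutanoyl]oxymethyl]phenyl (Z)-2-methylbut-2-enoate
Conditions: HF·pyridine, pyridine/THF, 0 °C → rt
Reagents that add atoms: none
Why: Fluoride-driven desilylation in a pyridine-buffered medium frees the primary alcohol without forming a basic alkoxide, so the angeloyl group should not move from the phenol oxygen to O10.

Step 7
Reactants: 14 2-(3-hydroxyprop-1-en-2-yl)-5-[[(2R)-2-methylbutanoyl]oxymethyl]phenyl (Z)-2-methylbut-2-enoate
Product: 15 2-(3-acetoxyprop-1-en-2-yl)-5-[[(2R)-2-methylbutanoyl]oxymethyl]phenyl (Z)-2-methylbut-2-enoate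
Conditions: Ac2O, pyridine, CH2Cl2, 0 °C → rt
Reagents that add atoms: acetic anhydride, CC(=O)OC(C)=O
Why: Pyridine-mediated acetylation of the primary allylic alcohol is fast, touches no stereocentre and needs no DMAP, so the angelate geometry is safe.

Step 8
Reactants: 15 2-(3-acetoxyprop-1-en-2-yl)-5-[[(2R)-2-methylbutanoyl]oxymethyl]phenyl (Z)-2-methylbut-2-enoate; 16 N-bromosuccinimide
Product: 19 2-[(2S)-1-acetoxy-3-bromo-2-hydroxypropan-2-yl]-5-[[(2R)-2-methylbutanoyl]oxymethyl]phenyl (Z)-2-methylbut-2-enoate, via dioxolanylium ion 17 (not isolated), via hemi-orthoester 18 (not isolated)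
Conditions: NBS (1.1 equiv), (DHQD)2PHAL or (DHQ)2PHAL (hydroquinidine or hydroquinine 1,4-phthalazinediyl diether, 10 mol %, using the one that gives S at C8 of 19), MeCN/H2O 10:1, −30 °C, dark; aq. Na2S2O3
Reagents that add atoms: N-bromosuccinimide (16), O=C1CCC(=O)N1Br; water, O
Why: Proposed new method: catalyst-bound NBS hands Br+ to the terminal carbon C9 of the styrene-type alkene, and as charge builds at benzylic C8 the carbonyl oxygen of the C10 acetate bonds to C8 anti to bromine to give ion 17; water then adds to the cationic C2 and hemi-orthoester 18 collapses to the primary acetate and tertiary alcohol of 19, any tertiary acetate reaching 19 by 1,2-acyl shift back through 18. The closest known reaction types are cinchona-dimer-catalysed halolactonisation and halocyclisation of 1,1-disubstituted aryl alkenes by carboxyl or amide oxygen, cinchona-catalysed bromohydroxylation of aryl alkenes with water, and the racemic wet Prévost–Woodward acyloxonium route to hydroxy esters; an ester carbonyl as internal nucleophile in a catalytic asymmetric version has not been shown. The only ring closed is the transient 1,3-dioxolan-2-ylium ring (5-exo, O to C8), and it is opened again in the same flask, so 19 is acyclic and the former carbonyl oxygen is O8. The C8 stereocentre is set by the catalyst, which must put bromine on the Re face so that oxygen enters on the Si face of C8 (ranking C10 > aryl > C9) to give (S)-19; the (R)-2-methylbutanoate is too remote to bias this. Site selectivity rests on the substrate: the 1,1-disubstituted aryl alkene is far more nucleophilic than the conjugated angelate alkene, Markovnikov polarisation sends bromine to C9, and five-membered capture by the alkyl acetate should outrun six-membered capture by the less basic aryl angelate carbonyl. Direct attack of water on C8 anti to bromine would give the same 19 with the same configuration, so the two oxygen-delivery paths converge.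

Step 9
Reactants: 19 2-[(2S)-1-acetoxy-3-bromo-2-hydroxypropan-2-yl]-5-[[(2R)-2-methylbutanoyl]oxymethyl]phenyl (Z)-2-methylbut-2-enoate
Product: 20 2-[(2R)-2-(acetoxymethyl)oxiran-2-yl]-5-[[(2R)-2-methylbutanoyl]oxymethyl]phenyl (Z)-2-methylbut-2-enoate (CNP0256757.1)
Conditions: K2CO3 (powdered, anhydrous), acetone, 0 °C → rt
Reagents that add atoms: none
Why: In this intramolecular Williamson-type 3-exo-tet displacement the C8 alkoxide attacks C9 and expels bromide without touching any bond at C8, so the configuration is kept (the descriptor changes from S to R only because CH2Br outranks CH2OAc while the ring CH2 does not), and a weak insoluble base in an aprotic solvent should spare the three esters.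

Compound list
1 | methyl 3-hydroxy-4-iodobenzoate | COC(=O)c1ccc(I)c(O)c1 | starting material
2 | 5-(hydroxymethyl)-2-iodophenol | OCc1ccc(I)c(O)c1 | intermediate
3 | (R)-2-methylbutanoic acid | CC[C@@H](C)C(=O)O | starting material
4 | (3-hydroxy-4-iodophenyl)methyl (2R)-2-methylbutanoate | Oc1cc(COC(=O)[C@H](C)CC)ccc1I | intermediate
5 | angelic acid, (Z)-2-methylbut-2-enoic acid | C/C=C(/C)C(=O)O | starting material
6 | 2,4,6-trichlorobenzoyl chloride | O=C(Cl)c1c(Cl)cc(Cl)cc1Cl | starting material
7 | angelic 2,4,6-trichlorobenzoic anhydride | C/C=C(/C)C(=O)OC(=O)c1c(Cl)cc(Cl)cc1Cl | intermediate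
8 | 2-iodo-5-[[(2R)-2-methylbutanoyl]oxymethyl]phenyl (Z)-2-methylbut-2-enoate | C/C=C(/C)C(=O)Oc1cc(COC(=O)[C@H](C)CC)ccc1I | intermediate
9 | 2-bromoallyl alcohol | OCC(Br)=C | starting material
10 | [(2-bromoprop-2-en-1-yl)oxy](tert-butyl)dimethylsilane | C=C(Br)CO[Si](C)(C)C(C)(C)C | intermediate
11 | zinc | [Zn] | starting material
12 | [2-[(Z)-2-methylbut-2-enoyl]oxy-4-[[(2R)-2-methylbutanoyl]oxymethyl]phenyl]zinc iodide | C/C=C(/C)C(=O)Oc1cc(COC(=O)[C@H](C)CC)ccc1[Zn]I | intermediate
13 | 2-[3-(tert-butyldimethylsilyloxy)prop-1-en-2-yl]-5-[[(2R)-2-methylbutanoyl]oxymethyl]phenyl (Z)-2-methylbut-2-enoate | C/C=C(/C)C(=O)Oc1cc(COC(=O)[C@H](C)CC)ccc1C(=C)CO[Si](C)(C)C(C)(C)C | intermediate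
14 | 2-(3-hydroxyprop-1-en-2-yl)-5-[[(2R)-2-methylbutanoyl]oxymethyl]phenyl (Z)-2-methylbut-2-enoate | C/C=C(/C)C(=O)Oc1cc(COC(=O)[C@H](C)CC)ccc1C(=C)CO | intermediate
15 | 2-(3-acetoxyprop-1-en-2-yl)-5-[[(2R)-2-methylbutanoyl]oxymethyl]phenyl (Z)-2-methylbut-2-enoate | C/C=C(/C)C(=O)Oc1cc(COC(=O)[C@H](C)CC)ccc1C(=C)COC(C)=O | intermediate
16 | N-bromosuccinimide | O=C1CCC(=O)N1Br | starting material
17 | (4S)-4-aryl-4-(bromomethyl)-2-methyl-1,3-dioxolan-2-ylium ion (aryl = the diester arene of 15) | C/C=C(/C)C(=O)Oc1cc(COC(=O)[C@H](C)CC)ccc1[C@@]1(CBr)COC(C)=[O+]1 | intermediate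
18 | (4S)-4-aryl-4-(bromomethyl)-2-methyl-1,3-dioxolan-2-ol (both C2 epimers; aryl as in 17) | C/C=C(/C)C(=O)Oc1cc(COC(=O)[C@H](C)CC)ccc1[C@@]1(CBr)COC(C)(O)O1 | intermediate
19 | 2-[(2S)-1-acetoxy-3-bromo-2-hydroxypropan-2-yl]-5-[[(2R)-2-methylbutanoyl]oxymethyl]phenyl (Z)-2-methylbut-2-enoate | C/C=C(/C)C(=O)Oc1cc(COC(=O)[C@H](C)CC)ccc1[C@](O)(COC(C)=O)CBr | intermediate
20 | 2-[(2R)-2-(acetoxymethyl)oxiran-2-yl]-5-[[(2R)-2-methylbutanoyl]oxymethyl]phenyl (Z)-2-methylbut-2-enoate | C/C=C(/C)C(=O)Oc1cc(COC(=O)[C@H](C)CC)ccc1[C@]1(COC(C)=O)CO1 | target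

Total step count: 9. Longest linear sequence: 8 (steps 1, 2, 3, 5, 6, 7, 8, 9). Step 4 is a one-step side branch.

Steps most likely to fail

Step 8.
- **What may go wrong:** Facial selectivity of bromenium transfer may be poor because the ortho-acyloxy group twists the arene out of the alkene plane. The benzylic C8–O bond of the dioxolanylium ring may open and reclose and so erode the configuration. The angelate carbonyl may take part, with scrambling of acyl groups.
- **Fallback (known chemistry):** It sets out from 14. A Katsuki–Sharpless asymmetric epoxidation (Ti(OiPr)4, L-(+)-diethyl tartrate, t-BuOOH, 4 Å molecular sieves, CH2Cl2, −20 °C) should give 2-[(2S)-2-(hydroxymethyl)oxiran-2-yl]-5-[[(2R)-2-methylbutanoyl]oxymethyl]phenyl (Z)-2-methylbut-2-enoate F1.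
- **Choice of tartrate:** L-(+)-tartrate is the enantiomer that turns allyl alcohol into (S)-glycidol. In F1 the aryl group takes the place of hydrogen as the lowest-ranked substituent, so the same face gives (S)-F1, which has the spatial arrangement of the target.
- **Return:** Acetylation (Ac2O, pyridine, CH2Cl2, 0 °C) comes back to the route at 20.

Step 9.
- **What may go wrong:** Acyl transfer to the C8 alkoxide, from the aryl angelate through a six-membered transition state or from the acetate through a five-membered one, may compete with ring closure. A freed phenoxide could then attack C9.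
- **Fallback:** The halohydrin logic is given up and oxygen is transferred directly to the C8=C9 alkene of 15 by a Shi-type epoxidation. This uses a chiral dioxirane made from a carbohydrate-derived N-aryl oxazolidinone ketone and KHSO5 (used as 2 KHSO5·KHSO4·K2SO4) in K2CO3/AcOH buffer, DME/dimethoxymethane–water, −10 °C.
- **Why it fits:** The method is known for 1,1-disubstituted aryl alkenes and needs no alkoxide next to the esters. The electrophilic oxidant should prefer the styrene-type alkene to the angelate. The ketone enantiomer is picked in a test run.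
- **Return:** It sets out from 15 and comes back at 20. No new compound is made on this way (F0).

Step 5.
- **What may go wrong:** Zinc insertion may be sluggish, the arylzinc may be protonated, or the ortho-substituted arylzinc may couple only slowly with the hindered 1,1-disubstituted vinyl bromide.
- **Fallback:** Polarity and order are reversed, setting out from 10 and 4.
- **First stage:** Miyaura borylation of 10 (bis(pinacolato)diboron, PdCl2(PPh3)2, PPh3, KOPh, toluene, 50 °C) gives tert-butyldimethyl[[2-(4,4,5,5-tetramethyl-1,3,2-dioxaborolan-2-yl)prop-2-en-1-yl]oxy]silane F2.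
- **Second stage:** Suzuki–Miyaura coupling of F2 with iodophenol 4 (PdCl2(dppf), K3PO4, THF/H2O, 50 °C), run before the base-labile aryl ester is in place, gives [4-[3-(tert-butyldimethylsilyloxy)prop-1-en-2-yl]-3-hydroxyphenyl]methyl (2R)-2-methylbutanoate F3.
- **Return:** Angeloylation of F3 with mixed anhydride 7 under the conditions of step 3 comes back to the route at 13.

Further compounds
F1 | step 8 | 2-[(2S)-2-(hydroxymethyl)oxiran-2-yl]-5-[[(2R)-2-methylbutanoyl]oxymethyl]phenyl (Z)-2-methylbut-2-enoate | C/C=C(/C)C(=O)Oc1cc(COC(=O)[C@H](C)CC)ccc1[C@]1(CO)CO1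
F0 | step 9 | none | none
F2 | step 5 | tert-butyldimethyl[[2-(4,4,5,5-tetramethyl-1,3,2-dioxaborolan-2-yl)prop-2-en-1-yl]oxy]silane | C=C(CO[Si](C)(C)C(C)(C)C)B1OC(C)(C)C(C)(C)O1
F3 | step 5 | [4-[3-(tert-butyldimethylsilyloxy)prop-1-en-2-yl]-3-hydroxyphenyl]methyl (2R)-2-methylbutanoate | Oc1cc(COC(=O)[C@H](C)CC)ccc1C(=C)CO[Si](C)(C)C(C)(C)C
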